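## Analysis of the target

The target (20) is a spiro-meroterpenoid. Ring A is a dearomatised acylphloroglucinol (C1' spiro carbon, C2' ketone, C3' gem-diprenyl carbon, C4' enol carbon, C5' carrying the isovaleryl group, C6' ketone), ring B a cyclohexane (C1', C1, C2, C6, C7, C8) and ring C a cyclopentane (C2 to C6); the ten terpenoid carbons are numbered like a geranyl chain whose two ends C1 and C8 both sit on C1', with C9 the methyl on C3 and C10 the methyl on C7. Rings B and C form a trans-hydrindane (H2 and H6 anti) that holds four of the five stereocentres: C2 (R), C6 (S), the tertiary carbinol C3 (S, OH cis to C1) and the tertiary carbinol C7 (S, OH equatorial, C10 axial). The fifth, C1' (S in the tautomer drawn), is stereogenic only because its two carbonyl neighbours differ: C2' is flanked by the gem-diprenyl carbon, C6' by the acyl-bearing carbon. In 20 the C2' carbonyl is axial on ring B, syn to H2 and to the axial C10 methyl. This is the real difficulty: ring A is flat and perpendicular to ring B, the two C1' epimers differ only in which remote edge of ring A carries the prenyl groups, so they should be close in energy, and an ordinary anti (SN2-type) closure onto C1' cannot tell C2' from C6'. The feature the plan exploits is the six-atom array O(C2')–C2'–C1'–C8–C7–C10 of rings A and B, in which C10 is 1,3-syn to the C2' oxygen: it is the retron of a [3,3] shift of an allyl ether joining O(C2') to C10. A second constraint is the ring fusion: C2 can be equilibrated only while C1 is a carbonyl carbon. Sensitive groups are the acidic, chelating, oxidisable β-triketone enol, the two prenyl alkenes (they would not survive hydration of another alkene) and the two tertiary alcohols; the C7 carbinol must not be made through a cation, because the syn-axial C2' oxygen would capture it.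

## Retrosynthetic reasoning

20 ⇒ 17 + 18. Both C3'–prenyl bonds are cut last. In 17, C3' is the only ring-A carbon that still bears hydrogen, so regiochemistry is automatic, no stereocentre is formed, and the prenyl alkenes never meet the hydration conditions.

17 ⇒ 15. The C7–O bond is cut to an exocyclic C7=C10 methylene. The forward step is a radical (hydrogen-atom-transfer) Markovnikov hydration, which avoids the C7 cation. The axial face of C7 is covered by the C2' carbonyl, so oxygen should enter equatorially and leave C10 axial.

15 ⇒ 14 (key disconnection). The C1'–C8 bond is cut and an O(C2')–C10 bond is drawn instead: a retro-Claisen step to an eight-membered aryl allyl ether. This is the cut that solves C1': in the forward [3,3] shift the carbon chain is handed from the C2' oxygen to C1', so C2' must end up next to C7 (axial), and the regiochemistry of an ether becomes the configuration of the spiro carbon. The same step closes ring B by ring contraction and dearomatises ring A.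

14 ⇒ 12. The C1'–C1 bond is cut to an aldehyde and an aromatic C–H. The forward reaction is an intramolecular reductive alkylation that closes the eight-membered ring. The two ring carbons ortho to the ether oxygen are equivalent, so only one macrocycle can form.

12 ⇒ 11 + 3. The O–C10 ether bond is cut. In 3 the hydroxyl para to the acyl group is the most acidic and the only one not hydrogen-bonded to the ketone, so a simple etherification picks exactly the oxygen that becomes O(C2').

11 ⇒ 10 ⇒ 8 ⇒ 7. The C10–Cl bond comes from an ene-type allylic chlorination of the isopropenyl group. The C2–H and C3–OH pair comes from reductive cleavage of the Cα–O bond of an α,β-epoxy aldehyde. C3 is set by epoxidation anti to the side chain on C6, and C2 by equilibration next to the aldehyde (formyl trans to both neighbours), which is what later makes the hydrindane trans.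

7 ⇒ 6 ⇒ 4. Ring C is opened by a retro-aldol condensation to a keto-aldehyde, which comes from oxidative cleavage of the ring of 4. C6 is bought from the chiral pool.

3 ⇒ 1 + 2. Friedel–Crafts acylation.

## Alternatives that were turned down

Alternative 1: the textbook disconnection cuts C1'–C1 and C1'–C8 in the polar sense, with the ring carbon of 3 as a twofold nucleophile and a C10 bis-electrophile. Forward: epoxidation of the isopropenyl group of 10 to epoxy aldehyde A1, reductive C-alkylation of 3 to A2, then base-induced 6-endo opening of the epoxide at C8 by C1' with dearomatisation, which would give 17 directly. It was turned down for two reasons. The closure is an anti opening in which C2' and C6' are indistinguishable at the transition state, so both C1' epimers are expected. Epoxidation of an isopropenyl group beside one stereocentre is unselective, so C7 is uncontrolled as well. Four isomers for the same number of steps is no gain.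

Alternative 2: a condensation/intramolecular Diels–Alder cascade that cuts C1'–C1 and C2–C6 and builds rings B and C at once from an open chain. Forward: Knoevenagel condensation of the (2E,6S)-hydroxy enal A3 with the gem-diprenyl trione A4 gives trienone A5. Its diene C1'=C8–C7=C6 adds to the vinyl group C1=C2 (type 1 cycloaddition of a 1,3,8-nonatriene) to give hydrindene A6, and a radical hydration of C7=C8 finishes. It is the shortest route on paper (five to six steps). It was turned down because three selectivities have no handle:
- Ring fusion: an unactivated dienophile on a three-atom tether gives little or cis preference.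
- C1': it follows from which carbonyl lies inside on the alkylidene, and that geometry equilibrates through the 2H-pyran valence isomers.
- Facial choice at C2: it rests on methyl versus hydroxyl at the quaternary C3.

In addition, the tertiary alcohol can add 1,6 to the trienone, and the last hydration must spare two prenyl groups.

Alternative 3: an oxidative radical spirocyclisation that cuts C1'–C8 and C7–O together. Forward: reductive alkylation of A4 with 10 gives A7. One-electron oxidation under oxygen makes the C1' radical, which closes 6-endo onto the isopropenyl group; oxygen then traps the C7 radical. It was turned down because the C1' radical is 1,3 to the gem-diprenyl carbon and should close 5-exo onto a prenyl group (a bicyclo[3.2.1]octane, the usual fate of such radicals) faster than 6-endo. The planar radical also has no preference for which carbonyl becomes axial, and a peroxyl radical beside two prenyl groups invites endoperoxides.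

Key step: step 9

Remark: 20 and the enolised compounds 15–19 are written as one tautomer of the 2-acyl-1,3-dione unit; the tautomers interconvert and count as one compound each.

## Route

Step 1
Reactants: 1 phloroglucinol; 2 3-methylbutanoyl chloride
Product: 3 3-methyl-1-(2,4,6-trihydroxyphenyl)butan-1-one
Conditions: AlCl3 (3.5 equiv), PhNO2–CH2Cl2, 0 °C to 40 °C; aq. HCl
Reagents that add atoms: none
Why: Friedel–Crafts C-acylation of the electron-rich triol; the first acyl group deactivates the ring, so monoacylation should prevail; no stereocentre.

Step 2
Reactants: 4 (4S)-limonene 1,2-oxide (cis/trans mixture)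
Product: 6 (3S)-6-oxo-3-(prop-1-en-2-yl)heptanal, via diol 5 (not isolated)
Conditions: H5IO6 (1.1 equiv), THF–H2O, 0 °C to rt
Reagents that add atoms: water, O
Why: Periodic acid hydrolyses the epoxide and cleaves the resulting glycol in one pot, so both diastereomers of 4 converge; the stereocentre (later C6) is not touched and the 1,1-disubstituted alkene is inert.

Step 3
Reactants: 6 (3S)-6-oxo-3-(prop-1-en-2-yl)heptanal
Product: 7 (5R)-2-methyl-5-(prop-1-en-2-yl)cyclopent-1-ene-1-carbaldehyde
Conditions: piperidine (cat.), AcOH (cat.), PhMe, reflux, Dean–Stark
Reagents that add atoms: none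
Why: Amine-catalysed intramolecular aldol condensation; the enamine of the aldehyde is the donor and the methyl ketone the acceptor (5-enolexo), which builds ring C with the aldehyde on C2 and the methyl on C3; the stereocentre is not α to a carbonyl and should be kept.

Step 4
Reactants: 7 (5R)-2-methyl-5-(prop-1-en-2-yl)cyclopent-1-ene-1-carbaldehyde
Product: 8 (1R,2R,5S)-5-methyl-2-(prop-1-en-2-yl)-6-oxabicyclo[3.1.0]hexane-1-carbaldehyde
Conditions: 30% H2O2, NaOH (cat.), MeOH, 0 °C
Reagents that add atoms: hydrogen peroxide, OO
Why: Weitz–Scheffer nucleophilic epoxidation of the enal; hydroperoxide addition is reversible and the ring closure should occur anti to the isopropenyl group on the neighbouring carbon, which fixes the C3–O bond trans to C7; the electron-rich isopropenyl alkene does not react with the nucleophilic oxidant.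

Step 5
Reactants: 8 (1R,2R,5S)-5-methyl-2-(prop-1-en-2-yl)-6-oxabicyclo[3.1.0]hexane-1-carbaldehyde
Product: 10 (1R,2S,5S)-2-hydroxy-2-methyl-5-(prop-1-en-2-yl)cyclopentane-1-carbaldehyde, via samarium enolate 9 (not isolated)
Conditions: SmI2 (2.1 equiv), THF, −78 °C, then MeOH; then Et3N (cat.), CH2Cl2, rt
Reagents that add atoms: none
Why: Single-electron reduction of the α,β-epoxy carbonyl: the ketyl cleaves the Cα–O bond, a second electron gives enolate 9, and the C3–O bond keeps its configuration. After protonation the amine equilibrates C2 through the enol, so the formyl group should settle trans to both the C9 methyl and the C7 side chain (and cis to the hydroxyl, which can hydrogen-bond to it).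

Step 6
Reactants: 10 (1R,2S,5S)-2-hydroxy-2-methyl-5-(prop-1-en-2-yl)cyclopentane-1-carbaldehyde
Product: 11 (1R,2S,5S)-5-(3-chloroprop-1-en-2-yl)-2-hydroxy-2-methylcyclopentane-1-carbaldehyde
Conditions: Ca(OCl)2, CO2 (dry ice), CH2Cl2–H2O, 0 °C
Reagents that add atoms: calcium hypochlorite (chlorine source through HOCl), [Ca+2].[O-]Cl.[O-]Cl
Why: Ene-type allylic chlorination of a 1,1-disubstituted alkene by hypochlorous acid: chlorine adds to the terminal carbon and the methyl loses a proton, giving the 2-(chloromethyl)allyl unit; the aldehyde and tertiary alcohol should tolerate the short, CO2-buffered two-phase reaction.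

Step 7
Reactants: 11 (1R,2S,5S)-5-(3-chloroprop-1-en-2-yl)-2-hydroxy-2-methylcyclopentane-1-carbaldehyde; 3 3-methyl-1-(2,4,6-trihydroxyphenyl)butan-1-one
Product: 12 (1R,2S,5S)-5-{3-[3,5-dihydroxy-4-(3-methylbutanoyl)phenoxy]prop-1-en-2-yl}-2-hydroxy-2-methylcyclopentane-1-carbaldehyde
Conditions: 3 (1.5 equiv), K2CO3 (1.0 equiv), NaI (cat.), acetone, rt
Reagents that add atoms: none
Why: Williamson etherification; the hydroxyl para to the acyl group is the most acidic and is not hydrogen-bonded to the ketone, so one equivalent of weak base in an aprotic solvent should give the mono-ether at that oxygen (the later O on C2') and O- rather than C-allylation; the hindered aldehyde is left alone.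

Step 8
Reactants: 12 (1R,2S,5S)-5-{3-[3,5-dihydroxy-4-(3-methylbutanoyl)phenoxy]prop-1-en-2-yl}-2-hydroxy-2-methylcyclopentane-1-carbaldehyde
Product: 14 eight-membered aryl allyl ether (2R,3S,6S) with ring O–C10H2–C7(=C8H2)–C6–C2–C1H2–C1'(ar)–C2'(ar), via ortho-quinone methide 13 (not isolated)
Conditions: L-proline (20 mol %), Hantzsch ester (1.3 equiv), EtOH–CH2Cl2, 40 °C, slow addition to 2 mM
Reagents that add atoms: none
Why: Organocatalytic reductive alkylation (Knoevenagel-type condensation, then transfer hydrogenation): the iminium ion of the aldehyde is attacked by the ring carbon ortho to the ether oxygen, loss of the amine gives ortho-quinone methide 13, and the Hantzsch ester delivers hydride to C1 irreversibly. The two ortho carbons are equivalent, so one macrocycle results; the Hantzsch ester does not reduce the free aldehyde, so the reversible condensation is drained through 13, and high dilution favours the ring over oligomers.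

Step 9
Reactants: 14 eight-membered aryl allyl ether (2R,3S,6S)
Product: 15 spiro trione (1'S,2R,3S,6S) with exocyclic C7=C10 methylene and unsubstituted C3'
Conditions: PhNEt2 (degassed), 170 °C, sealed tube
Reagents that add atoms: none
Why: Proposed new method: a transannular, ring-contracting aromatic Claisen rearrangement; the closest known reactions are the dearomatising ortho-Claisen shift of allyl ethers of acylphloroglucinols onto a substituted ring carbon and the ring-contracting Ireland–Claisen rearrangement of macrolactones. The O–C10–C7=C8 allyl ether and the C2'=C1' bond of the arene form the six-centre array: C8 bonds to C1', the O–C10 bond breaks, C7=C10 becomes the new 1,1-disubstituted alkene, and the dienone tautomerises to the stable enolised trione, which together with the loss of medium-ring strain should drive the reaction. Ring B is closed by transannular C1'–C8 bond formation across the eight-membered ring (8 to 6 contraction); ring B and the pericyclic ring share C1', C8 and C7 like the two rings of a bicyclo[3.3.1]nonane. The only new stereocentre is C1': the migrating carbon is delivered from the C2' oxygen, so C2' must end up gauche to C7, that is axial on ring B and syn to C10. A chair for ring B is possible only with H2 axial and pointing at the ether oxygen, because the trans-fused ring C needs C3 and C5 equatorial; C2'=O therefore comes out cis to H2 as in 20, and the other epimer would need a boat. Regioselectivity needs no help: C8 cannot reach the other ortho carbon (C3') without a meta-bridged ring, and a following Cope shift to C5' is blocked by the acyl group. The basic solvent should suppress acid-promoted addition of the new enol to the exocyclic alkene and dehydration at C3.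

Step 10
Reactants: 15 spiro trione (1'S,2R,3S,6S) with exocyclic C7=C10 methylene
Product: 17 spiro trione diol (1'S,2R,3S,6S,7S) with unsubstituted C3', via hydroperoxide 16 (not isolated)
Conditions: Mn(dpm)3 (10 mol %), PhSiH3, O2 (1 atm), i-PrOH–CH2Cl2, 0 °C; then PPh3
Reagents that add atoms: dioxygen, O=O
Why: Mukaiyama hydration: hydrogen-atom transfer from a manganese hydride to C10 gives the tertiary C7 radical, oxygen traps it and PPh3 reduces hydroperoxide 16. A radical rather than a cationic hydration is used because a C7 cation would be captured by the syn-axial C2' oxygen. The axial face of C7 is covered by the C2' carbonyl, so oxygen should enter from the equatorial side, leaving OH equatorial and C10 axial (7S).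

Step 11
Reactants: 17 spiro trione diol (1'S,2R,3S,6S,7S); 18 prenyl bromide
Product: 20 target, (1'S,2R,3S,6S,7S)-spiro trione with gem-diprenyl C3', via monoprenyl trione 19 (not isolated)
Conditions: NaOMe (2.5 equiv), 18 (2.3 equiv), MeOH, 0 °C to rt
Reagents that add atoms: none
Why: C-alkylation of the vinylogous acid at C3', the only ring-A carbon that still bears hydrogen; monoprenyl compound 19 is still acidic and is alkylated again to the quaternary carbon. The protic solvent favours C- over O-alkylation, the tertiary alcohols do not react, and two identical groups create no stereocentre.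

## Compound list

1 | phloroglucinol (benzene-1,3,5-triol) | Oc1cc(O)cc(O)c1 | starting material
2 | 3-methylbutanoyl chloride (isovaleryl chloride) | CC(C)CC(Cl)=O | starting material
3 | 3-methyl-1-(2,4,6-trihydroxyphenyl)butan-1-one | CC(C)CC(=O)c1c(O)cc(O)cc1O | intermediate
4 | (4S)-limonene 1,2-oxide, (4S)-1-methyl-4-(prop-1-en-2-yl)-7-oxabicyclo[4.1.0]heptane, cis/trans mixture | CC12OC1C[C@H](CC2)C(C)=C | starting material
5 | (4S)-1-methyl-4-(prop-1-en-2-yl)cyclohexane-1,2-diol (mixture at C1 and C2) | CC1(O)C(O)C[C@H](CC1)C(C)=C | intermediate (not isolated)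
6 | (3S)-6-oxo-3-(prop-1-en-2-yl)heptanal | CC(=O)CC[C@@H](CC=O)C(C)=C | intermediate
7 | (5R)-2-methyl-5-(prop-1-en-2-yl)cyclopent-1-ene-1-carbaldehyde | CC1=C(C=O)[C@H](CC1)C(C)=C | intermediate
8 | (1R,2R,5S)-5-methyl-2-(prop-1-en-2-yl)-6-oxabicyclo[3.1.0]hexane-1-carbaldehyde | O=C[C@]12O[C@@]1(C)CC[C@@H]2C(C)=C | intermediate
9 | samarium enolate of 10, written as the free enol (1S,3R)-2-(hydroxymethylidene)-1-methyl-3-(prop-1-en-2-yl)cyclopentan-1-ol | OC=C1[C@H](CC[C@]1(C)O)C(C)=C | intermediate (not isolated)
10 | (1R,2S,5S)-2-hydroxy-2-methyl-5-(prop-1-en-2-yl)cyclopentane-1-carbaldehyde | O=C[C@@H]1[C@H](CC[C@]1(C)O)C(C)=C | intermediate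
11 | (1R,2S,5S)-5-(3-chloroprop-1-en-2-yl)-2-hydroxy-2-methylcyclopentane-1-carbaldehyde | O=C[C@@H]1[C@H](CC[C@]1(C)O)C(=C)CCl | intermediate
12 | (1R,2S,5S)-5-{3-[3,5-dihydroxy-4-(3-methylbutanoyl)phenoxy]prop-1-en-2-yl}-2-hydroxy-2-methylcyclopentane-1-carbaldehyde | O=C[C@@H]1[C@H](CC[C@]1(C)O)C(=C)COc1cc(O)c(C(=O)CC(C)C)c(O)c1 | intermediate
13 | macrocyclic ortho-quinone methide (2R,3S,6S), C1'=C1 exocyclic to the dienone ring | C=C1COC2=CC(O)=C(C(=O)CC(C)C)C(=O)C2=C[C@@H]3[C@@H]1CC[C@]3(C)O | intermediate (not isolated)
14 | eight-membered aryl allyl ether (2R,3S,6S), ring O–C10H2–C7(=C8H2)–C6–C2–C1H2–C1'–C2' | C=C1COc2cc(O)c(C(=O)CC(C)C)c(O)c2C[C@@H]3[C@@H]1CC[C@]3(C)O | intermediate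
15 | spiro trione (1'S,2R,3S,6S) with exocyclic C7=C10 methylene, C3' unsubstituted | C1C(=O)[C@@]2(C[C@@H]3[C@H](CC[C@]3(C)O)C(=C)C2)C(=O)C(C(=O)CC(C)C)=C1O | intermediate
16 | C7 hydroperoxide (1'S,2R,3S,6S,7S) | C1C(=O)[C@@]2(C[C@@H]3[C@H](CC[C@]3(C)O)[C@@](C)(OO)C2)C(=O)C(C(=O)CC(C)C)=C1O | intermediate (not isolated)
17 | spiro trione diol (1'S,2R,3S,6S,7S), C3' unsubstituted | C1C(=O)[C@@]2(C[C@@H]3[C@H](CC[C@]3(C)O)[C@@](C)(O)C2)C(=O)C(C(=O)CC(C)C)=C1O | intermediate
18 | prenyl bromide (1-bromo-3-methylbut-2-ene) | CC(C)=CCBr | starting material
19 | 3'-monoprenyl trione (mixture at C3') | CC(C)=CCC1C(=O)[C@@]2(C[C@@H]3[C@H](CC[C@]3(C)O)[C@@](C)(O)C2)C(=O)C(C(=O)CC(C)C)=C1O | intermediate (not isolated)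
20 | (1S,3'S,3a'R,7'S,7a'S)-3',4,7'-trihydroxy-3',7'-dimethyl-3-(3-methylbutanoyl)-5,5-bis(3-methylbut-2-en-1-yl)-1',2',3',3a',4',6',7',7a'-octahydrospiro[cyclohex-3-ene-1,5'-indene]-2,6-dione | CC(C)=CCC1(CC=C(C)C)C(=O)[C@@]2(C[C@@H]3[C@H](CC[C@]3(C)O)[C@@](C)(O)C2)C(=O)C(C(=O)CC(C)C)=C1O | target

## Step count and least certain steps

Total step count: 11. Longest linear sequence: 10 steps (4 to 20, steps 2 to 11); step 1 is a one-step branch that joins in step 7.

Step 9 (key step). The bicyclic transition state holds the sp2 carbon C7 at a bridgehead of the forming bicyclo[3.3.1] array. The barrier may therefore be high enough that ionisation of the allyl ether, dehydration at C3 or acid-promoted addition of the product enol to the new alkene runs first. Fallback with known chemistry, from 14 back to 15: ionise the allyl aryl ether with zerovalent palladium (Pd(PPh3)4, or Pd2(dba)3 with a chiral diphosphine) in THF at rt. The π-allyl/phenoxide pair should reclose at carbon C1' (Tsuji–Trost O-to-C allyl transfer, an intramolecular dearomatising allylic alkylation). The geometric relay is lost, so the ligand becomes the control element for C1' and the epimer has to be separated. This fallback makes no compound outside the list (F0).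

Step 8. Intermolecular condensation (oligomers and methylene-bridged dimers) may outrun closure of the eight-membered ring. Fallback, from 11 and 3 back to 15: run the same proline/Hantzsch ester reductive alkylation intermolecularly to give the C-alkylated allyl chloride F1, then close ring B directly by C-allylation at C1' with K2CO3 in aqueous methanol (six-membered ring, fast). This bypasses 14 and the relay, so 15 has to be separated from its C1' epimer F2.

Step 5. Over-reduction or pinacol coupling of the aldehyde by SmI2 may occur, or the tertiary hydroxyl may be lost (back to the enal) during the equilibration. Fallback, from 8 back to 10: oxidise the aldehyde with NaClO2 to epoxy acid F3, esterify with TMSCHN2 to epoxy ester F4, open with SmI2/MeOH (well precedented for α,β-epoxy esters) to hydroxy ester F5, equilibrate C2 with NaOMe and reduce with i-Bu2AlH at −78 °C to 10.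

Step 10. The free enolic position C3' may be oxidised under the aerobic manganese conditions, or facial selectivity in the oxygen capture may be incomplete. Fallback, from 15 back to 20: prenylate first (NaOMe, 18) to the gem-diprenyl alkene F6, which has no oxidisable ring C–H, then hydrate under the same hydrogen-atom-transfer conditions. This relies on the faster hydrogen-atom transfer to the 1,1-disubstituted alkene than to the trisubstituted prenyl alkenes and gives 20 directly.

Step 11. O-prenylation of the ambident trione anion may compete with C-prenylation, most of all in the second alkylation. Fallback, from 17 back to 20: double C-allylation with allyl methyl carbonate and Pd(PPh3)4 (C-selective for stabilised enolates) to diallyl trione F7, then double cross-metathesis with 2-methyl-2-butene and the second-generation Grubbs catalyst.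

## Further compounds

F0 | step 9 | none | none
F1 | step 8 | 1-[3-{[(1R,2S,5S)-5-(3-chloroprop-1-en-2-yl)-2-hydroxy-2-methylcyclopentyl]methyl}-2,4,6-trihydroxyphenyl]-3-methylbutan-1-one | CC(C)CC(=O)c1c(O)cc(O)c(C[C@@H]2[C@H](CC[C@]2(C)O)C(=C)CCl)c1O
F2 | step 8 | C1' epimer of 15, spiro trione (1'R,2R,3S,6S) | C1C(=O)[C@]2(C[C@@H]3[C@H](CC[C@]3(C)O)C(=C)C2)C(=O)C(C(=O)CC(C)C)=C1O
F3 | step 5 | (1R,2R,5S)-5-methyl-2-(prop-1-en-2-yl)-6-oxabicyclo[3.1.0]hexane-1-carboxylic acid | OC(=O)[C@]12O[C@@]1(C)CC[C@@H]2C(C)=C
F4 | step 5 | methyl (1R,2R,5S)-5-methyl-2-(prop-1-en-2-yl)-6-oxabicyclo[3.1.0]hexane-1-carboxylate | COC(=O)[C@]12O[C@@]1(C)CC[C@@H]2C(C)=C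
F5 | step 5 | methyl (1R,2S,5S)-2-hydroxy-2-methyl-5-(prop-1-en-2-yl)cyclopentane-1-carboxylate | COC(=O)[C@@H]1[C@H](CC[C@]1(C)O)C(C)=C
F6 | step 10 | gem-diprenyl spiro trione (1'S,2R,3S,6S) with exocyclic C7=C10 methylene | CC(C)=CCC1(CC=C(C)C)C(=O)[C@@]2(C[C@@H]3[C@H](CC[C@]3(C)O)C(=C)C2)C(=O)C(C(=O)CC(C)C)=C1O
F7 | step 11 | 3',3'-diallyl spiro trione diol (1'S,2R,3S,6S,7S) | C=CCC1(CC=C)C(=O)[C@@]2(C[C@@H]3[C@H](CC[C@]3(C)O)[C@@](C)(O)C2)C(=O)C(C(=O)CC(C)C)=C1O
A1 | alternative 1 | (1R,2S,5S)-2-hydroxy-2-methyl-5-(2-methyloxiran-2-yl)cyclopentane-1-carbaldehyde (mixture at the oxirane carbon) | O=C[C@@H]1[C@H](CC[C@]1(C)O)C1(C)CO1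
A2 | alternative 1 | 1-[2,4,6-trihydroxy-3-{[(1R,2S,5S)-2-hydroxy-2-methyl-5-(2-methyloxiran-2-yl)cyclopentyl]methyl}phenyl]-3-methylbutan-1-one (mixture at the oxirane carbon) | CC(C)CC(=O)c1c(O)cc(O)c(C[C@@H]2[C@H](CC[C@]2(C)O)C2(C)CO2)c1O
A3 | alternative 2 | (2E,6S)-6-hydroxy-2,6-dimethylocta-2,7-dienal | C=C[C@@](C)(O)CC/C=C(\C)C=O
A4 | alternative 2 | 3-hydroxy-2-(3-methylbutanoyl)-4,4-bis(3-methylbut-2-en-1-yl)cyclohex-2-ene-1,5-dione (enol form of the gem-diprenyl trione) | CC(C)=CCC1(CC=C(C)C)C(=O)CC(=O)C(C(=O)CC(C)C)=C1O
A5 | alternative 2 | Knoevenagel trienone from A3 and A4 (6S, C6=C7 E, alkylidene geometry not fixed) | CC(C)=CCC1(CC=C(C)C)C(=O)C(=C/C(C)=C/CC[C@](C)(O)C=C)C(=O)C(C(=O)CC(C)C)=C1O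
A6 | alternative 2 | hydrindene cycloadduct with C7=C8 alkene (isomer needed for 20) | CC(C)=CCC1(CC=C(C)C)C(=O)[C@@]2(C[C@@H]3[C@H](CC[C@]3(C)O)C(C)=C2)C(=O)C(C(=O)CC(C)C)=C1O
A7 | alternative 3 | gem-diprenyl dienol-one alkylated at C1' with the (1R,2S,5S)-2-hydroxy-2-methyl-5-(prop-1-en-2-yl)cyclopentylmethyl group | CC(C)=CCC1(CC=C(C)C)C(=O)C(C[C@@H]2[C@H](CC[C@]2(C)O)C(C)=C)=C(O)C(C(=O)CC(C)C)=C1O
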